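**Plan**

1. The target is read as (1S,2R,5R,6R)-2,6-bis(4-hydroxy-3-methoxyphenyl)-3,7-dioxabicyclo[3.3.0]octan-1-ol. Ring A is C1–C2–O3–C4–C5 and ring B is C5–C6–O7–C8–C1; C1 carries the OH, the C2 aryl is exo and cis to it, the C6 aryl is endo.
2. Retrosynthesis: phenols from silyl ethers; the C4–O3 ether from a lactone (C4=O) through the triol; C5–H and C6–H from a C5=C6 bond; the resulting hydroxy-dihydrofuran lactone is then cut at C1–C5 and O7–C8 in one step.
3. Enabling feature: the tertiary carbinol C1 is bonded to the ring B OCH2 carbon C8 and faces the unit C5–C6–O7 across the ring fusion. With C4 as a carbonyl this is the product pattern of an interrupted Feist–Benary reaction between an α-chloro ketone (C1=O, C8–Cl) and a β-keto ester enolate (C4–C5–C6–O7), here tethered through the ester oxygen O3.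
4. Forward: vanillin gives one silyl aldehyde that serves both halves (epoxy alcohol by kinetic resolution; acyl Meldrum's acid). Ester union, epoxide to chlorohydrin to chloro ketone, then one base-mediated step closes ring A (aldol) and ring B (O-alkylation). Hydrogenation, lactone to cyclic ether and desilylation follow.
5. Stereochemistry: C2 comes from the Sharpless kinetic resolution; C1 from C2 in the bicyclisation; C5 and C6 from syn hydrogenation on the hydroxyl-bearing convex face, which gives the endo C6 aryl directly. Later steps are base- or fluoride-mediated and break no bond at a stereocentre.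

Key step: step 9

Notation: Ar = 3-methoxy-4-(triisopropylsilyloxy)phenyl.

**Route**

Step 1
Reactants: 1 vanillin; 2 chlorotriisopropylsilane
Product: 3 3-methoxy-4-(triisopropylsilyloxy)benzaldehyde
Conditions: imidazole, DMF, rt
Reagents that add atoms: chlorotriisopropylsilane, CC(C)[Si](Cl)(C(C)C)C(C)C
Why: Standard silylation of a phenol with a silyl chloride and imidazole; the bulky triisopropylsilyl ether is chosen because it should survive carbonate base, hydride and hydrogenation and is removed at the end by fluoride without acid.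

Step 2
Reactants: 3 3-methoxy-4-(triisopropylsilyloxy)benzaldehyde; 4 vinylmagnesium bromide
Product: 5 racemic 1-Ar-prop-2-en-1-ol
Conditions: THF, −78 to 0 °C; aq. NH4Cl
Reagents that add atoms: vinylmagnesium bromide, C=C[Mg]Br
Why: Grignard 1,2-addition to an aromatic aldehyde gives the secondary allylic alcohol as a racemate, which is acceptable because the next step resolves it.

Step 3
Reactants: 5 racemic 1-Ar-prop-2-en-1-ol; 6 tert-butyl hydroperoxide
Product: 7 (R)-Ar[(2S)-oxiran-2-yl]methanol
Conditions: Ti(OiPr)4 (10 mol%), D-(−)-diisopropyl tartrate (12 mol%), t-BuOOH (0.45 equiv), 4 Å molecular sieves, CH2Cl2, −20 °C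
Reagents that add atoms: tert-butyl hydroperoxide, CC(C)(C)OO
Why: Sharpless kinetic resolution, in which the D-(−)-tartrate catalyst should epoxidise the (S)-alcohol much faster than its antipode and on one alkene face, so that stopping below half conversion gives the erythro epoxy alcohol whose benzylic carbinol centre (the future C2) has the required configuration while the (R)-alcohol stays behind.

Step 4
Reactants: 3 3-methoxy-4-(triisopropylsilyloxy)benzaldehyde; 8 sodium chlorite
Product: 9 3-methoxy-4-(triisopropylsilyloxy)benzoic acid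
Conditions: NaClO2, NaH2PO4, 2-methyl-2-butene, t-BuOH/H2O, rt
Reagents that add atoms: sodium chlorite, [Na+].[O-]Cl=O
Why: Pinnick oxidation of the aldehyde at weakly acidic pH, with 2-methyl-2-butene scavenging hypochlorous acid so that the electron-rich ring is not chlorinated and the silyl ether survives.

Step 5
Reactants: 9 3-methoxy-4-(triisopropylsilyloxy)benzoic acid; 10 Meldrum's acid
Product: 11 5-[hydroxy(Ar)methylidene]-2,2-dimethyl-1,3-dioxane-4,6-dione
Conditions: DCC, DMAP, CH2Cl2, 0 °C to rt; cold aq. KHSO4 wash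
Reagents that add atoms: Meldrum's acid, CC1(C)OC(=O)CC(=O)O1
Why: Carbodiimide-mediated C-acylation of Meldrum's acid by a carboxylic acid gives the enolised acyl Meldrum's acid, a bench-stable precursor of an acylketene.

Step 6
Reactants: 7 (R)-Ar[(2S)-oxiran-2-yl]methanol; 11 5-[hydroxy(Ar)methylidene]-2,2-dimethyl-1,3-dioxane-4,6-dione
Product: 13 (R)-Ar[(2S)-oxiran-2-yl]methyl 3-Ar-3-oxopropanoate, via aroylketene 12 (not isolated)
Conditions: toluene, 80 °C, slow addition of 11 to 7
Reagents that add atoms: acyl Meldrum's acid 11, COc1cc(C(O)=C2C(=O)OC(C)(C)OC2=O)ccc1O[Si](C(C)C)(C(C)C)C(C)C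
Why: Thermolysis of the acyl Meldrum's acid releases acetone and CO2 to give aroylketene 12, which the secondary alcohol traps under neutral conditions (acylketene acylation) to form the β-keto ester without breaking the C–O bond of the stereocentre.

Step 7
Reactants: 13 (R)-Ar[(2S)-oxiran-2-yl]methyl 3-Ar-3-oxopropanoate; 14 lithium chloride
Product: 15 (1R,2R)-3-chloro-2-hydroxy-1-Ar-propyl 3-Ar-3-oxopropanoate
Conditions: LiCl, AcOH, THF, rt
Reagents that add atoms: lithium chloride, [Li+].[Cl-]
Why: Chloride opens the terminal epoxide by SN2 attack at the unhindered CH2 carbon under weakly acidic conditions that should neither enolise the keto ester nor ionise the benzylic ester, and the carbinol centre so formed is removed in the next step.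

Step 8
Reactants: 15 (1R,2R)-3-chloro-2-hydroxy-1-Ar-propyl 3-Ar-3-oxopropanoate
Product: 16 (1R)-3-chloro-2-oxo-1-Ar-propyl 3-Ar-3-oxopropanoate
Conditions: Dess–Martin periodinane, NaHCO3, CH2Cl2, 0 °C to rt
Reagents that add atoms: none
Why: Dess–Martin oxidation of the secondary chlorohydrin gives the chloromethyl ketone under buffered, non-basic conditions that should leave the now acidic benzylic α-hydrogen and the active methylene untouched.

Step 9
Reactants: 16 (1R)-3-chloro-2-oxo-1-Ar-propyl 3-Ar-3-oxopropanoate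
Product: 18 (1S,2R)-1-hydroxy-2,6-bis(Ar)-3,7-dioxabicyclo[3.3.0]oct-5-en-4-one, via aldol chlorohydrin 17 (not isolated)
Conditions: K2CO3 (1.2 equiv), MeCN, 0 °C to rt
Reagents that add atoms: none
Why: Proposed new method: this is an ester-tethered interrupted Feist–Benary bicyclisation, and its closest known relatives are the intermolecular interrupted Feist–Benary reaction of β-keto esters with α-halo ketones (aldol addition, then O-alkylation to a 3-hydroxy-2,3-dihydrofuran) and the base-mediated intramolecular aldol of acyloin β-keto esters. K2CO3 should deprotonate only the β-keto ester methylene, and the enolate carbon C5 then adds reversibly to the ketone C1, which is activated by its two α-heteroatom substituents, in a 5-(enolexo)-exo-trig aldol that closes lactone ring A and gives alkoxide 17. The aroyl enolate oxygen O7 then displaces chloride at C8 in an irreversible 5-exo-tet O-alkylation (directly or by way of the spiro-epoxide that the C1 alkoxide can form), which closes dihydrofuran ring B and keeps the C1 hydroxyl because no acid is present to dehydrate it to the furan. The one new stereocentre, C1, is set by C2: in the aldol transition state the C2 aryl group sits next to the small carbonyl oxygen and away from the chloromethyl arm, and because the aldol is reversible the product-determining ring B closure should also favour the isomer with that aryl group on the convex face, so the C1 hydroxyl ends up cis to the C2 aryl group. The step needs carbonyl addition to outrun direct SN2 C-alkylation at C8 (a six-ring closure) and needs C2 not to enolise; the five-ring aldol, the use of chloride in place of a better leaving group and a weak heterogeneous base at 0 °C are what should secure this.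

Step 10
Reactants: 18 (1S,2R)-1-hydroxy-2,6-bis(Ar)-3,7-dioxabicyclo[3.3.0]oct-5-en-4-one
Product: 19 (1S,2R,5R,6R)-1-hydroxy-2,6-bis(Ar)-3,7-dioxabicyclo[3.3.0]octan-4-one
Conditions: H2 (1–4 atm), palladium on carbon (10%), EtOAc, rt, stopped at one equivalent of uptake
Reagents that add atoms: none
Why: Heterogeneous hydrogenation adds both hydrogens to the tetrasubstituted C5=C6 bond from one face, and since the bicyclo[3.3.0] system strongly prefers a cis ring fusion the hydrogen at C5 should arrive on the face of the C1 hydroxyl (which can also anchor the substrate on the metal), so syn addition places H6 on that face and the C6 aryl on the concave face, the endo configuration of the target.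

Step 11
Reactants: 19 (1S,2R,5R,6R)-1-hydroxy-2,6-bis(Ar)-3,7-dioxabicyclo[3.3.0]octan-4-one
Product: 20 (3S,4R,5R)-3-[(R)-hydroxy(Ar)methyl]-4-(hydroxymethyl)-5-Ar-oxolan-3-ol
Conditions: LiAlH4, THF, 0 °C; then H2O, aq. NaOH
Reagents that add atoms: none
Why: Hydride reduction of the lactone to the primary and benzylic alcohols touches no stereocentre, and fast carbonyl addition at low temperature should outrun enolisation at C5 and thus β-elimination of the ring B oxygen.

Step 12
Reactants: 20 (3S,4R,5R)-3-[(R)-hydroxy(Ar)methyl]-4-(hydroxymethyl)-5-Ar-oxolan-3-ol; 21 p-toluenesulfonyl chloride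
Product: 23 (1S,2R,5R,6R)-2,6-bis(Ar)-3,7-dioxabicyclo[3.3.0]octan-1-ol, via primary tosylate 22 (not isolated)
Conditions: TsCl (1.1 equiv), pyridine, CH2Cl2, 0 °C; then 40 °C
Reagents that add atoms: none
Why: Chemoselective sulfonylation of the primary hydroxyl followed by intramolecular Williamson-type etherification (5-exo-tet) by the benzylic hydroxyl closes ring A with retention at C2 because the C2–O bond is never broken, and the basic medium should not ionise the acid-labile endo aryl ether at C6.

Step 13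
Reactants: 23 (1S,2R,5R,6R)-2,6-bis(Ar)-3,7-dioxabicyclo[3.3.0]octan-1-ol
Product: 24 (1S,2R,5R,6R)-2,6-bis(4-hydroxy-3-methoxyphenyl)-3,7-dioxabicyclo[3.3.0]octan-1-ol
Conditions: Bu4NF, AcOH, THF, 0 °C to rt
Reagents that add atoms: none
Why: Fluoride cleaves both aryl silyl ethers, and the acetic acid buffer keeps the phenols protonated so that no quinone methide pathway should epimerise the benzylic ether centres.

**Compound list**

1 | vanillin (4-hydroxy-3-methoxybenzaldehyde) | COc1cc(C=O)ccc1O | starting material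
2 | chlorotriisopropylsilane | CC(C)[Si](Cl)(C(C)C)C(C)C | starting material
3 | 3-methoxy-4-(triisopropylsilyloxy)benzaldehyde | COc1cc(C=O)ccc1O[Si](C(C)C)(C(C)C)C(C)C | intermediate
4 | vinylmagnesium bromide | C=C[Mg]Br | starting material
5 | racemic 1-[3-methoxy-4-(triisopropylsilyloxy)phenyl]prop-2-en-1-ol | COc1cc(C(O)C=C)ccc1O[Si](C(C)C)(C(C)C)C(C)C | intermediate
6 | tert-butyl hydroperoxide | CC(C)(C)OO | starting material
7 | (R)-[3-methoxy-4-(triisopropylsilyloxy)phenyl][(2S)-oxiran-2-yl]methanol | COc1cc([C@H]([C@@H]2CO2)O)ccc1O[Si](C(C)C)(C(C)C)C(C)C | intermediate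
8 | sodium chlorite | [Na+].[O-]Cl=O | starting material
9 | 3-methoxy-4-(triisopropylsilyloxy)benzoic acid | COc1cc(C(=O)O)ccc1O[Si](C(C)C)(C(C)C)C(C)C | intermediate
10 | Meldrum's acid (2,2-dimethyl-1,3-dioxane-4,6-dione) | CC1(C)OC(=O)CC(=O)O1 | starting material
11 | 5-[hydroxy(Ar)methylidene]-2,2-dimethyl-1,3-dioxane-4,6-dione | COc1cc(C(O)=C2C(=O)OC(C)(C)OC2=O)ccc1O[Si](C(C)C)(C(C)C)C(C)C | intermediate
12 | aroylketene, 3-Ar-3-oxoprop-1-en-1-one (not isolated) | COc1cc(C(=O)C=C=O)ccc1O[Si](C(C)C)(C(C)C)C(C)C | intermediate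
13 | (R)-Ar[(2S)-oxiran-2-yl]methyl 3-Ar-3-oxopropanoate | COc1cc([C@H]([C@@H]2CO2)OC(=O)CC(=O)c2ccc(O[Si](C(C)C)(C(C)C)C(C)C)c(OC)c2)ccc1O[Si](C(C)C)(C(C)C)C(C)C | intermediate
14 | lithium chloride | [Li+].[Cl-] | starting material
15 | (1R,2R)-3-chloro-2-hydroxy-1-Ar-propyl 3-Ar-3-oxopropanoate | COc1cc([C@H]([C@@H](O)CCl)OC(=O)CC(=O)c2ccc(O[Si](C(C)C)(C(C)C)C(C)C)c(OC)c2)ccc1O[Si](C(C)C)(C(C)C)C(C)C | intermediate
16 | (1R)-3-chloro-2-oxo-1-Ar-propyl 3-Ar-3-oxopropanoate | COc1cc([C@H](C(=O)CCl)OC(=O)CC(=O)c2ccc(O[Si](C(C)C)(C(C)C)C(C)C)c(OC)c2)ccc1O[Si](C(C)C)(C(C)C)C(C)C | intermediate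
17 | (4R,5R)-4-(chloromethyl)-4-hydroxy-3-[3-methoxy-4-(triisopropylsilyloxy)benzoyl]-5-Ar-oxolan-2-one, present as its potassium enolate, C3 undefined (not isolated) | COc1cc([C@H]2OC(=O)C(C(=O)c3ccc(O[Si](C(C)C)(C(C)C)C(C)C)c(OC)c3)[C@]2(O)CCl)ccc1O[Si](C(C)C)(C(C)C)C(C)C | intermediate
18 | (1S,2R)-1-hydroxy-2,6-bis(Ar)-3,7-dioxabicyclo[3.3.0]oct-5-en-4-one | COc1cc([C@H]2OC(=O)C3=C(c4ccc(O[Si](C(C)C)(C(C)C)C(C)C)c(OC)c4)OC[C@]23O)ccc1O[Si](C(C)C)(C(C)C)C(C)C | intermediate
19 | (1S,2R,5R,6R)-1-hydroxy-2,6-bis(Ar)-3,7-dioxabicyclo[3.3.0]octan-4-one | COc1cc([C@H]2OC(=O)[C@@H]3[C@H](c4ccc(O[Si](C(C)C)(C(C)C)C(C)C)c(OC)c4)OC[C@]23O)ccc1O[Si](C(C)C)(C(C)C)C(C)C | intermediate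
20 | (3S,4R,5R)-3-[(R)-hydroxy(Ar)methyl]-4-(hydroxymethyl)-5-Ar-oxolan-3-ol | COc1cc([C@@H](O)[C@@]2(O)CO[C@@H](c3ccc(O[Si](C(C)C)(C(C)C)C(C)C)c(OC)c3)[C@H]2CO)ccc1O[Si](C(C)C)(C(C)C)C(C)C | intermediate
21 | p-toluenesulfonyl chloride | Cc1ccc(S(=O)(=O)Cl)cc1 | starting material
22 | [(2R,3R,4S)-4-hydroxy-4-[(R)-hydroxy(Ar)methyl]-2-Ar-oxolan-3-yl]methyl 4-methylbenzenesulfonate (not isolated) | COc1cc([C@@H](O)[C@@]2(O)CO[C@@H](c3ccc(O[Si](C(C)C)(C(C)C)C(C)C)c(OC)c3)[C@H]2COS(=O)(=O)c2ccc(C)cc2)ccc1O[Si](C(C)C)(C(C)C)C(C)C | intermediate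
23 | (1S,2R,5R,6R)-2,6-bis(Ar)-3,7-dioxabicyclo[3.3.0]octan-1-ol | COc1cc([C@H]2OC[C@@H]3[C@H](c4ccc(O[Si](C(C)C)(C(C)C)C(C)C)c(OC)c4)OC[C@]23O)ccc1O[Si](C(C)C)(C(C)C)C(C)C | intermediate
24 | (1S,2R,5R,6R)-2,6-bis(4-hydroxy-3-methoxyphenyl)-3,7-dioxabicyclo[3.3.0]octan-1-ol | COc1cc([C@H]2OC[C@@H]3[C@H](c4ccc(O)c(OC)c4)OC[C@]23O)ccc1O | target

**Step count**

Total: 13 steps. Longest linear sequence: 11 steps (1, 2, 3, 6, 7, 8, 9, 10, 11, 12, 13); steps 4 and 5 form the side branch.

**Steps most likely to fail**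

Step 9 (proposed method). Three processes could defeat it: loss of configuration at C2 by enolisation of the α-acyloxy ketone before ring closure; direct C-alkylation of the keto ester at the chloromethyl carbon ahead of the aldol; and poor facial selectivity at C1. The fallback uses the known untethered interrupted Feist–Benary reaction, sets out from 7 and 11, and returns at 18. Epoxy alcohol 7 is silylated (Et3SiCl, imidazole) to triethyl{(R)-Ar[(2S)-oxiran-2-yl]methoxy}silane F1. It is opened with LiCl/AcOH to (2R,3R)-1-chloro-3-Ar-3-(triethylsilyloxy)propan-2-ol F2 and oxidised with Dess–Martin periodinane to (3R)-1-chloro-3-Ar-3-(triethylsilyloxy)propan-2-one F3. The alkyl silyl ether is then removed selectively (HF·pyridine, THF, 0 °C) to give (3R)-1-chloro-3-hydroxy-3-Ar-propan-2-one F4. Separately, 11 is heated in methanol to methyl 3-Ar-3-oxopropanoate F5. F4 and F5 are joined under soft enolisation (MgBr2·OEt2, Et3N, CH2Cl2, 0 °C): magnesium held between the free α-hydroxyl and the ketone should direct the enolate to the face away from the aryl group, which gives the same C1 configuration as the tethered reaction, and O-alkylation follows on warming. The product, methyl (4S)-4-hydroxy-4-[(R)-hydroxy(Ar)methyl]-2-Ar-4,5-dihydrofuran-3-carboxylate F6, is lactonised with catalytic DBU to 18.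

Step 10. The tetrasubstituted, electron-poor alkene may reduce slowly, and hydrogenolysis of the benzylic lactone C2–O3 bond or of the allylic C1–OH bond may compete. The fallback changes the order of events, sets out from 18 and returns at 23. The lactone carbonyl is reduced first with DIBAL-H (CH2Cl2, −78 to 0 °C) to (3S)-3-[(R)-hydroxy(Ar)methyl]-4-(hydroxymethyl)-5-Ar-2,3-dihydrofuran-3-ol F7. Ring A is then closed by Mitsunobu cyclodehydration (PPh3, diisopropyl azodicarboxylate, THF, 0 °C), with the primary allylic hydroxyl activated and the benzylic hydroxyl as nucleophile, to give (1S,2R)-2,6-bis(Ar)-3,7-dioxabicyclo[3.3.0]oct-5-en-1-ol F8. The electron-rich enol ether of F8, which now carries benzylic ethers and no benzylic ester, is hydrogenated (H2, palladium on carbon, EtOAc, trace Et3N) from the hydroxyl face to give 23.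

Step 6. The acidic acyl Meldrum's acid at 80 °C may open the epoxide or ionise the electron-rich benzylic alcohol before acyl transfer. The fallback moves the thermal step away from the sensitive alcohol, sets out from 11 and 7, and returns at 13. Compound 11 is heated alone with 2-methylpropane-2-thiol in toluene to give S-tert-butyl 3-Ar-3-oxopropanethioate F9. F9 is then transesterified with 7 at room temperature by thiophilic activation with AgOCOCF3 in THF, which gives 13.

Further compounds
F1 | step 9 | triethyl{(R)-Ar[(2S)-oxiran-2-yl]methoxy}silane | COc1cc([C@H]([C@@H]2CO2)O[Si](CC)(CC)CC)ccc1O[Si](C(C)C)(C(C)C)C(C)C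
F2 | step 9 | (2R,3R)-1-chloro-3-Ar-3-(triethylsilyloxy)propan-2-ol | COc1cc([C@H]([C@@H](O)CCl)O[Si](CC)(CC)CC)ccc1O[Si](C(C)C)(C(C)C)C(C)C
F3 | step 9 | (3R)-1-chloro-3-Ar-3-(triethylsilyloxy)propan-2-one | COc1cc([C@H](C(=O)CCl)O[Si](CC)(CC)CC)ccc1O[Si](C(C)C)(C(C)C)C(C)C
F4 | step 9 | (3R)-1-chloro-3-hydroxy-3-Ar-propan-2-one | COc1cc([C@H](C(=O)CCl)O)ccc1O[Si](C(C)C)(C(C)C)C(C)C
F5 | step 9 | methyl 3-Ar-3-oxopropanoate | COC(=O)CC(=O)c1ccc(O[Si](C(C)C)(C(C)C)C(C)C)c(OC)c1
F6 | step 9 | methyl (4S)-4-hydroxy-4-[(R)-hydroxy(Ar)methyl]-2-Ar-4,5-dihydrofuran-3-carboxylate | COC(=O)C1=C(c2ccc(O[Si](C(C)C)(C(C)C)C(C)C)c(OC)c2)OC[C@]1(O)[C@H](O)c1ccc(O[Si](C(C)C)(C(C)C)C(C)C)c(OC)c1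
F7 | step 10 | (3S)-3-[(R)-hydroxy(Ar)methyl]-4-(hydroxymethyl)-5-Ar-2,3-dihydrofuran-3-ol | COc1cc([C@@H](O)[C@@]2(O)COC(c3ccc(O[Si](C(C)C)(C(C)C)C(C)C)c(OC)c3)=C2CO)ccc1O[Si](C(C)C)(C(C)C)C(C)C
F8 | step 10 | (1S,2R)-2,6-bis(Ar)-3,7-dioxabicyclo[3.3.0]oct-5-en-1-ol | COc1cc([C@H]2OCC3=C(c4ccc(O[Si](C(C)C)(C(C)C)C(C)C)c(OC)c4)OC[C@]23O)ccc1O[Si](C(C)C)(C(C)C)C(C)C
F9 | step 6 | S-tert-butyl 3-Ar-3-oxopropanethioate | CC(C)(C)SC(=O)CC(=O)c1ccc(O[Si](C(C)C)(C(C)C)C(C)C)c(OC)c1
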